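**Retrosynthetic overview**
1. Target 21 ⇐ O‑protected ketone 19 by one global O‑dealkylation (last step).
2. 19 ⇐ cross‑conjugated dienone 17: C1 (propenyl) and C2 (H) are set together by axial conjugate propenylation and kinetic protonation.
3. 17 ⇐ dienyl triflate 9 + pyridine aldehyde 14 (C2–C(=O) bond by Ni/Cr coupling, then oxidation); 14 from a Suzuki coupling and ortho‑lithiation/formylation.
4. 9 ⇐ octalone 7 ⇐ acyclic dienal 3 by a one‑pot Brønsted‑acid organocatalysed conjugate‑ene/carbonyl‑ene bicyclisation (ring B first, then ring A; sets C4a and C8a).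
5. 3 ⇐ (S)‑citronellal 2 ⇐ achiral citral 1 by organocatalytic asymmetric transfer hydrogenation (sets C7, which controls every later centre).

Assumption: decalin locants are those of the octahydronaphthalene (C1 propenyl, C2 acyl, C4/C7 methyl, C4a/C8a ring fusion). The SMILES is read as (1S,2S,4aS,7S,8aR): trans‑fused, C7‑methyl equatorial, C1‑propenyl axial and cis to the C2 acyl group. Citral, 5‑bromo‑2,4‑dimethoxypyridine, (4‑tert‑butoxyphenyl)boronic acid and (E)‑1‑bromopropene are taken as commercial.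

**Route**

Step 1
Reactants: 1 citral (E/Z mixture)
Product: 2 (S)-citronellal
Conditions: (S)-TRIP morpholinium salt (10 mol%), Hantzsch ester (1.1 equiv), THF, 50 °C, 24 h
Reagents that add atoms: none
Why: Iminium‑ion organocatalysis with a chiral phosphate counter‑anion (asymmetric counteranion‑directed transfer hydrogenation): the geranial and neral iminium ions equilibrate, and the (S)-TRIP anion steers hydride transfer from the Hantzsch ester to one face of C3, setting the methyl‑bearing centre (future C7) as S in about 90% ee.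

Step 2
Reactants: 2 (S)-citronellal
Product: 3 (2E,5S)-5,9-dimethyldeca-2,8-dienal
Conditions: Ph3P=CHCHO (1.1 equiv), toluene, 80 °C
Reagents that add atoms: (triphenylphosphoranylidene)acetaldehyde, O=CC=P(c1ccccc1)(c1ccccc1)c1ccccc1
Why: Wittig olefination with a stabilised ylide gives the (E)-enal selectively, and the β‑stereocentre cannot enolise.

Step 3
Reactants: 3 (2E,5S)-5,9-dimethyldeca-2,8-dienal
Product: 5 (4aS,7S,8aR)-7-methyl-4-methylidenedecahydronaphthalen-2-ol (C2 epimer mixture), via monocyclic ene aldehyde 4 (not isolated)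
Conditions: (S,S)-IDPi [imidodiphosphorimidate Brønsted acid built from two (S)-3,3′-bis(3,5-bis(trifluoromethyl)phenyl)-BINOL units, N‑SO2CF3 groups] (3 mol%), CHCl3, −20 °C → rt
Reagents that add atoms: none
Why: Proposed new method: the confined strong Brønsted acid protonates the enal oxygen, the trisubstituted C8=C9 alkene attacks the β‑carbon through a chair transition state with the C5 methyl and the (E)-enophile equatorial (substrate‑controlled, giving trans C4a/C8a), loss of a methyl proton from the tertiary cation gives aldehyde 4 (formal type 1 conjugate ene), and the same acid then activates 4 for a type 2 carbonyl‑ene closure of ring A onto the new isopropenyl group; the closest known reaction types are the Lewis‑acid ene cyclisation of citronellal‑derived alkylidene malonates and Brønsted‑acid carbonyl‑ene/Prins cyclisations of citronellal‑type aldehydes.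

Step 4
Reactants: 5 (4aS,7S,8aR)-7-methyl-4-methylidenedecahydronaphthalen-2-ol
Product: 7 (4aS,7S,8aR)-4,7-dimethyl-4a,5,6,7,8,8a-hexahydronaphthalen-2(1H)-one, via exo-methylene ketone 6 (not isolated)
Conditions: Dess–Martin periodinane (1.2 equiv), CH2Cl2, rt; aq. NaHCO3/Na2S2O3 wash; then DBU (0.2 equiv), CH2Cl2, rt
Reagents that add atoms: none
Why: Dess–Martin oxidation converts both carbinol epimers to one ketone, and base then moves the exocyclic β,γ‑alkene into conjugation to give the favoured endocyclic enone without touching the ring‑fusion centres.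

Step 5
Reactants: 7 (4aS,7S,8aR)-4,7-dimethyl-4a,5,6,7,8,8a-hexahydronaphthalen-2(1H)-one
Product: 9 (4aS,7S,8aS)-4,7-dimethyl-4a,5,6,7,8,8a-hexahydronaphthalen-2-yl trifluoromethanesulfonate, via lithium dienolate 8 (not isolated)
Conditions: LiN(iPr)2 (1.1 equiv), THF, −78 °C; PhNTf2 (1.1 equiv), −78 → 0 °C
Reagents that add atoms: N-phenylbis(trifluoromethanesulfonimide), O=S(=O)(N(c1ccccc1)S(=O)(=O)C(F)(F)F)C(F)(F)F
Why: Kinetic α′‑deprotonation of the enone at C1 gives the cross‑conjugated dienolate, which is O‑triflated to the 2‑triflyloxy‑1,3‑diene (enol triflate formation; the 8aS label is a priority change only).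

Step 6
Reactants: 10 5-bromo-2,4-dimethoxypyridine; 11 (4-tert-butoxyphenyl)boronic acid
Product: 12 5-(4-tert-butoxyphenyl)-2,4-dimethoxypyridine
Conditions: Pd(PPh3)4 (3 mol%), K2CO3 (2 equiv), 1,4-dioxane/H2O 4:1, 90 °C
Reagents that add atoms: none
Why: Suzuki–Miyaura cross‑coupling at the only C–Br bond.

Step 7
Reactants: 12 5-(4-tert-butoxyphenyl)-2,4-dimethoxypyridine
Product: 14 5-(4-tert-butoxyphenyl)-2,4-dimethoxypyridine-3-carbaldehyde, via 3-pyridyllithium 13 (not isolated)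
Conditions: n-BuLi (1.1 equiv), THF, −78 → −30 °C; DMF (2 equiv), −78 °C → rt
Reagents that add atoms: N,N-dimethylformamide, CN(C)C=O
Why: Directed ortho‑metalation occurs at C3, the position flanked by both methoxy groups, and the aryllithium is formylated by DMF.

Step 8
Reactants: 9 dienyl triflate; 14 5-(4-tert-butoxyphenyl)-2,4-dimethoxypyridine-3-carbaldehyde
Product: 16 [5-(4-tert-butoxyphenyl)-2,4-dimethoxypyridin-3-yl][(4aS,7S,8aR)-4,7-dimethyl-4a,5,6,7,8,8a-hexahydronaphthalen-2-yl]methanol (carbinol epimers), via dienylchromium dichloride 15 (not isolated)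
Conditions: CrCl2 (4 equiv), NiCl2 (2 mol%), DMF, rt
Reagents that add atoms: none
Why: Nozaki–Hiyama–Kishi coupling: zerovalent nickel inserts into the C–OTf bond, the dienyl group passes to trivalent chromium and adds 1,2 to the hindered aldehyde; the carbinol configuration is irrelevant.

Step 9
Reactants: 16 dienyl(pyridyl)methanol
Product: 17 [5-(4-tert-butoxyphenyl)-2,4-dimethoxypyridin-3-yl][(4aS,7S,8aR)-4,7-dimethyl-4a,5,6,7,8,8a-hexahydronaphthalen-2-yl]methanone
Conditions: Dess–Martin periodinane (1.3 equiv), CH2Cl2, 0 °C → rt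
Reagents that add atoms: none
Why: Dess–Martin oxidation of the doubly activated (allylic/benzylic) alcohol gives the cross‑conjugated dienone, which has no epimerisable centre.

Step 10
Reactants: 17 cross-conjugated dienone
Product: 19 [5-(4-tert-butoxyphenyl)-2,4-dimethoxypyridin-3-yl][(1S,2S,4aS,7S,8aR)-4,7-dimethyl-1-[(E)-prop-1-enyl]-1,2,4a,5,6,7,8,8a-octahydronaphthalen-2-yl]methanone, via lithium enolate 18 (not isolated)
Conditions: (E)-1-bromopropene (2.4 equiv), t-BuLi (4.8 equiv), Et2O, −78 °C; CuI (1.2 equiv), −40 °C; 17, −78 °C; AcOH (3 equiv) in THF, −78 °C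
Reagents that add atoms: (E)-1-bromopropene, C/C=C/Br
Why: Gilman cuprate 1,4‑addition: the (E)-propenyl group (geometry retained through Br–Li exchange and transfer from copper) attacks C1 axially, anti to the pseudoaxial C8a–H of the trans‑fused ring, giving the axial propenyl group (C1 S), and the dienolate is then protonated kinetically at C2 from the face opposite that propenyl group (held axial by allylic 1,3‑strain), placing the acyl group cis to propenyl (C2 S) and leaving C3=C4 out of conjugation.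

Step 11
Reactants: 19 protected ketone
Product: 21 4-hydroxy-5-(4-hydroxyphenyl)-3-[(1S,2S,4aS,7S,8aR)-4,7-dimethyl-1-[(E)-prop-1-enyl]-1,2,4a,5,6,7,8,8a-octahydronaphthalene-2-carbonyl]pyridin-2(1H)-one, via tris(trimethylsilyl) ether 20 (not isolated)
Conditions: Me3SiCl (6 equiv), NaI (6 equiv), MeCN, 0 °C → rt; then H2O, 0 °C
Reagents that add atoms: none
Why: Me3SiI made in the flask cleaves the lactim methyl ether, the vinylogous methyl ester (4‑OMe) and the aryl tert‑butyl ether under non‑basic conditions (SN2 at methyl, SN1 at tert‑butyl), and water hydrolyses the silyl ethers to the 4‑hydroxy‑2‑pyridone without enolising C2.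

**Compound list**
1 | citral (3,7-dimethylocta-2,6-dienal, E/Z mixture) | CC(C)=CCCC(C)=CC=O | starting material
2 | (S)-citronellal [(3S)-3,7-dimethyloct-6-enal] | O=CC[C@@H](C)CCC=C(C)C | intermediate
3 | (2E,5S)-5,9-dimethyldeca-2,8-dienal | O=C/C=C/C[C@@H](C)CCC=C(C)C | intermediate
4 | 2-[(1R,2S,5S)-5-methyl-2-(prop-1-en-2-yl)cyclohexyl]acetaldehyde | O=CC[C@H]1C[C@@H](C)CC[C@@H]1C(C)=C | intermediate
5 | (4aS,7S,8aR)-7-methyl-4-methylidenedecahydronaphthalen-2-ol (C2 epimers) | OC1C[C@H]2C[C@@H](C)CC[C@@H]2C(=C)C1 | intermediate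
6 | (4aS,7S,8aR)-7-methyl-4-methylideneoctahydronaphthalen-2(1H)-one | O=C1C[C@H]2C[C@@H](C)CC[C@@H]2C(=C)C1 | intermediate
7 | (4aS,7S,8aR)-4,7-dimethyl-4a,5,6,7,8,8a-hexahydronaphthalen-2(1H)-one | O=C1C[C@H]2C[C@@H](C)CC[C@@H]2C(C)=C1 | intermediate
8 | lithium (4aS,7S,8aS)-4,7-dimethyl-4a,5,6,7,8,8a-hexahydronaphthalen-2-olate | [Li]OC1=C[C@H]2C[C@@H](C)CC[C@@H]2C(C)=C1 | intermediate
9 | (4aS,7S,8aS)-4,7-dimethyl-4a,5,6,7,8,8a-hexahydronaphthalen-2-yl trifluoromethanesulfonate | O=S(=O)(OC1=C[C@H]2C[C@@H](C)CC[C@@H]2C(C)=C1)C(F)(F)F | intermediate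
10 | 5-bromo-2,4-dimethoxypyridine | COc1cc(OC)c(Br)cn1 | starting material
11 | (4-tert-butoxyphenyl)boronic acid | CC(C)(C)Oc1ccc(B(O)O)cc1 | starting material
12 | 5-(4-tert-butoxyphenyl)-2,4-dimethoxypyridine | COc1cc(OC)c(-c2ccc(OC(C)(C)C)cc2)cn1 | intermediate
13 | [5-(4-tert-butoxyphenyl)-2,4-dimethoxypyridin-3-yl]lithium | [Li]c1c(OC)ncc(-c2ccc(OC(C)(C)C)cc2)c1OC | intermediate
14 | 5-(4-tert-butoxyphenyl)-2,4-dimethoxypyridine-3-carbaldehyde | O=Cc1c(OC)ncc(-c2ccc(OC(C)(C)C)cc2)c1OC | intermediate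
15 | [(4aS,7S,8aS)-4,7-dimethyl-4a,5,6,7,8,8a-hexahydronaphthalen-2-yl]chromium dichloride | Cl[Cr](Cl)C1=C[C@H]2C[C@@H](C)CC[C@@H]2C(C)=C1 | intermediate
16 | [5-(4-tert-butoxyphenyl)-2,4-dimethoxypyridin-3-yl][(4aS,7S,8aR)-4,7-dimethyl-4a,5,6,7,8,8a-hexahydronaphthalen-2-yl]methanol (carbinol epimers) | COc1ncc(-c2ccc(OC(C)(C)C)cc2)c(OC)c1C(O)C1=C[C@H]2C[C@@H](C)CC[C@@H]2C(C)=C1 | intermediate
17 | [5-(4-tert-butoxyphenyl)-2,4-dimethoxypyridin-3-yl][(4aS,7S,8aR)-4,7-dimethyl-4a,5,6,7,8,8a-hexahydronaphthalen-2-yl]methanone | COc1ncc(-c2ccc(OC(C)(C)C)cc2)c(OC)c1C(=O)C1=C[C@H]2C[C@@H](C)CC[C@@H]2C(C)=C1 | intermediate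
18 | lithium enolate of 19 (exocyclic C2=C(OLi) dienolate, C1 as in 19) | C/C=C/[C@H]1[C@H]2C[C@@H](C)CC[C@@H]2C(C)=CC1=C(O[Li])c1c(OC)ncc(-c2ccc(OC(C)(C)C)cc2)c1OC | intermediate
19 | [5-(4-tert-butoxyphenyl)-2,4-dimethoxypyridin-3-yl][(1S,2S,4aS,7S,8aR)-4,7-dimethyl-1-[(E)-prop-1-enyl]-1,2,4a,5,6,7,8,8a-octahydronaphthalen-2-yl]methanone | C/C=C/[C@H]1[C@H]2C[C@@H](C)CC[C@@H]2C(C)=C[C@H]1C(=O)c1c(OC)ncc(-c2ccc(OC(C)(C)C)cc2)c1OC | intermediate
20 | tris(trimethylsilyl) ether of 21 (2,4-bis(trimethylsilyloxy)pyridine, aryl OSiMe3) | C/C=C/[C@H]1[C@H]2C[C@@H](C)CC[C@@H]2C(C)=C[C@H]1C(=O)c1c(O[Si](C)(C)C)ncc(-c2ccc(O[Si](C)(C)C)cc2)c1O[Si](C)(C)C | intermediate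
21 | 4-hydroxy-5-(4-hydroxyphenyl)-3-[(1S,2S,4aS,7S,8aR)-4,7-dimethyl-1-[(E)-prop-1-enyl]-1,2,4a,5,6,7,8,8a-octahydronaphthalene-2-carbonyl]pyridin-2(1H)-one (CNP0267724.3) | C/C=C/[C@H]1[C@H]2C[C@@H](C)CC[C@@H]2C(C)=C[C@H]1C(=O)c1c(O)c(-c2ccc(O)cc2)c[nH]c1=O | target

**Step count**
Total: 11 steps. Longest linear sequence: 9 steps (steps 1–5 and 8–11, from citral); the pyridine fragment takes 2 steps (6 and 7).

**Three steps most likely to fail, with fallbacks**

Step 3 (the proposed new bicyclisation). The acid may stop at aldehyde 4, divert to a dihydropyran by hetero‑Diels–Alder closure, or oligomerise the substrate. The fallback uses known stepwise Lewis‑acid chemistry; it sets out from 2 and comes back to the route at 5. Knoevenagel condensation of 2 with dimethyl malonate (piperidinium acetate, CH2Cl2) gives dimethyl 2-[(3S)-3,7-dimethyloct-6-en-1-ylidene]propanedioate F1. FeCl3 on Al2O3 (CH2Cl2, −78 °C) then effects the established type 1 ene cyclisation of the doubly activated enophile to dimethyl 2-[(1S,2S,5S)-5-methyl-2-(prop-1-en-2-yl)cyclohexyl]propanedioate F2. Krapcho demethoxycarbonylation (LiCl, wet DMSO, 150 °C) gives methyl 2-[(1R,2S,5S)-5-methyl-2-(prop-1-en-2-yl)cyclohexyl]acetate F3. Reduction with i-Bu2AlH (toluene, −78 °C) gives aldehyde 4, here isolated, and Me2AlCl (CH2Cl2, −78 → 0 °C) closes ring A by the known type 2 carbonyl‑ene reaction to 5.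

Step 10 (conjugate propenylation and protonation). The twisted, di‑ortho‑substituted aroyl dienone may react sluggishly, or the bulky enolate may protonate unselectively. The fallback performs the same stereochemical operation on a small, reactive acceptor and attaches the pyridine afterwards; it sets out from 9 and comes back at 19. Reductive carbonylation of 9 (Pd(OAc)2, 1,3-bis(diphenylphosphino)propane, CO 1 atm, Et3SiH, Et3N, DMF, 70 °C) gives (4aS,7S,8aR)-4,7-dimethyl-4a,5,6,7,8,8a-hexahydronaphthalene-2-carbaldehyde F4. The Gilman reagent of step 10 with Me3SiCl (Et2O, −78 °C) gives the trimethylsilyl dienol ether F5. Buffered hydrolysis (AcOH, THF/H2O, −20 °C) protonates C2 anti to the axial propenyl group to give (1S,2S,4aS,7S,8aR)-4,7-dimethyl-1-[(E)-prop-1-enyl]-1,2,4a,5,6,7,8,8a-octahydronaphthalene-2-carbaldehyde F6. Aryllithium 13 adds to F6 at −78 °C to give the carbinol F7, and Dess–Martin oxidation gives 19.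

Step 11 (global dealkylation). Me3SiI or adventitious HI may enolise C2, or move or hydroiodinate the C3=C4 alkene. The fallback removes the alkyl groups before any sensitive centre exists; it sets out from 17 and comes back at 20 and thus 21. BBr3 (CH2Cl2, −78 → 0 °C) converts 17 into 3-[(4aS,7S,8aR)-4,7-dimethyl-4a,5,6,7,8,8a-hexahydronaphthalene-2-carbonyl]-4-hydroxy-5-(4-hydroxyphenyl)pyridin-2(1H)-one F8. This is persilylated in the flask with N,O-bis(trimethylsilyl)acetamide (THF, rt) to the tris(trimethylsilyl) dienone F9. The Gilman reagent of step 10 followed by the AcOH quench at −78 °C then gives 20, and aqueous work‑up gives 21.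

**Further compounds**
F1 | step 3 | dimethyl 2-[(3S)-3,7-dimethyloct-6-en-1-ylidene]propanedioate | COC(=O)C(=CC[C@@H](C)CCC=C(C)C)C(=O)OC
F2 | step 3 | dimethyl 2-[(1S,2S,5S)-5-methyl-2-(prop-1-en-2-yl)cyclohexyl]propanedioate | COC(=O)C(C(=O)OC)[C@H]1C[C@@H](C)CC[C@@H]1C(C)=C
F3 | step 3 | methyl 2-[(1R,2S,5S)-5-methyl-2-(prop-1-en-2-yl)cyclohexyl]acetate | COC(=O)C[C@H]1C[C@@H](C)CC[C@@H]1C(C)=C
F4 | step 10 | (4aS,7S,8aR)-4,7-dimethyl-4a,5,6,7,8,8a-hexahydronaphthalene-2-carbaldehyde | O=CC1=C[C@H]2C[C@@H](C)CC[C@@H]2C(C)=C1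
F5 | step 10 | trimethylsilyl dienol ether of F6 (exocyclic C2=CH–OSiMe3) | C/C=C/[C@H]1[C@H]2C[C@@H](C)CC[C@@H]2C(C)=CC1=CO[Si](C)(C)C
F6 | step 10 | (1S,2S,4aS,7S,8aR)-4,7-dimethyl-1-[(E)-prop-1-enyl]-1,2,4a,5,6,7,8,8a-octahydronaphthalene-2-carbaldehyde | C/C=C/[C@H]1[C@H]2C[C@@H](C)CC[C@@H]2C(C)=C[C@H]1C=O
F7 | step 10 | [5-(4-tert-butoxyphenyl)-2,4-dimethoxypyridin-3-yl][(1S,2S,4aS,7S,8aR)-4,7-dimethyl-1-[(E)-prop-1-enyl]-1,2,4a,5,6,7,8,8a-octahydronaphthalen-2-yl]methanol (carbinol epimers) | C/C=C/[C@H]1[C@H]2C[C@@H](C)CC[C@@H]2C(C)=C[C@H]1C(O)c1c(OC)ncc(-c2ccc(OC(C)(C)C)cc2)c1OC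
F8 | step 11 | 3-[(4aS,7S,8aR)-4,7-dimethyl-4a,5,6,7,8,8a-hexahydronaphthalene-2-carbonyl]-4-hydroxy-5-(4-hydroxyphenyl)pyridin-2(1H)-one | O=C(C1=C[C@H]2C[C@@H](C)CC[C@@H]2C(C)=C1)c1c(O)c(-c2ccc(O)cc2)c[nH]c1=O
F9 | step 11 | tris(trimethylsilyl) ether of F8 | O=C(C1=C[C@H]2C[C@@H](C)CC[C@@H]2C(C)=C1)c1c(O[Si](C)(C)C)ncc(-c2ccc(O[Si](C)(C)C)cc2)c1O[Si](C)(C)C
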